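**Strategy.** The furan-3(2H)-one ring (O, C10, C1, C2, C3; germacrane numbering) is disconnected to an oxirane on C10–C1 that carries a C2=C3 vinyl group. The ring oxygen already sits on the quaternary stereocentre C10, and C3 lies two atoms beyond C1. A copper-catalysed vinyl-oxirane ring expansion moves that oxygen from C1 to C3, so the three-membered ring becomes the five-membered one with C10 intact. A singlet-oxygen ene oxidation then installs the C1 ketone. The precursor is an open-chain triene monoepoxide assembled by Stille coupling. The ten-membered ring and the trans-fused α-methylene lactone are closed afterwards in one chromium-mediated allylation, and C6 is inverted during the final esterification.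

Key step: step 9

Remark: germacrane numbering (C1–C15) is used for skeleton atoms throughout; (R)-2-vinyloxirane and the L-fructose-derived enantiomer of the Shi ketone are taken as purchasable.

**Step 1**
Reactants: 1 (R)-2-vinyloxirane
Product: 2 (S)-hex-1-en-5-yn-3-ol
Conditions: LiC≡CH·H2NCH2CH2NH2, DMSO, rt; then H2O
Reagents that add atoms: lithium acetylide ethylenediamine complex, [Li+].[C-]#C.NCCN
Why: SN2 opening of the oxirane by acetylide at the unhindered CH2 terminus leaves the carbinol centre (future C8) untouched, and its descriptor becomes S only through the changed CIP ranking.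

**Step 2**
Reactants: 2 (S)-hex-1-en-5-yn-3-ol
Product: 3 (S)-tert-butyl(hex-1-en-5-yn-3-yloxy)dimethylsilane
Conditions: TBSCl, imidazole, DMF, rt
Reagents that add atoms: tert-butyldimethylsilyl chloride, CC(C)(C)[Si](C)(C)Cl
Why: Standard silylation, which keeps the C8 oxygen from acting as an internal nucleophile in steps 3 to 11.

**Step 3**
Reactants: 3 (S)-tert-butyl(hex-1-en-5-yn-3-yloxy)dimethylsilane
Product: 5 tert-butyl{[(3S,5E)-6-iodo-5-methylhexa-1,5-dien-3-yl]oxy}dimethylsilane, via alkenyldimethylalane 4 (not isolated)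
Conditions: AlMe3, Cp2ZrCl2 (cat.), CH2Cl2, 0 °C to rt; then I2, THF, −30 °C
Reagents that add atoms: trimethylaluminium, C[Al](C)C; iodine, II
Why: Negishi zirconium-catalysed syn-carboalumination puts methyl on the internal and aluminium on the terminal alkyne carbon, and iodinolysis with retention gives the E-iodoalkene (future C1=C10), the terminal alkene being inert to this catalyst.

**Step 4**
Reactants: 6 but-2-ynoic acid
Product: 7 (Z)-3-iodobut-2-enoic acid
Conditions: NaI, AcOH, 115 °C
Reagents that add atoms: sodium iodide, [Na+].[I-]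
Why: Anti hydroiodination of the ynoic acid (iodide conjugate addition, then protonation) gives the Z-β-iodo acid and so fixes the future 4Z-alkene.

**Step 5**
Reactants: 7 (Z)-3-iodobut-2-enoic acid
Product: 9 (Z)-3-iodo-N-methoxy-N-methylbut-2-enamide, via acid chloride 8 (not isolated)
Conditions: (COCl)2, DMF (cat.), CH2Cl2, 0 °C; then MeNH(OMe)·HCl, pyridine, 0 °C to rt
Reagents that add atoms: N,O-dimethylhydroxylamine hydrochloride, CNOC.Cl
Why: Acid chloride formation and amidation give the Weinreb amide without touching the Z-alkene.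

**Step 6**
Reactants: 9 (Z)-3-iodo-N-methoxy-N-methylbut-2-enamide; 10 (E)-1,2-bis(tributylstannyl)ethene (excess)
Product: 11 (2Z,4E)-N-methoxy-N,3-dimethyl-5-(tributylstannyl)penta-2,4-dienamide
Conditions: PdCl2(MeCN)2 (cat.), DMF, rt
Reagents that add atoms: none
Why: Stille coupling at one tin terminus of the excess distannane proceeds with retention at both alkenes.

**Step 7**
Reactants: 5 tert-butyl{[(3S,5E)-6-iodo-5-methylhexa-1,5-dien-3-yl]oxy}dimethylsilane; 11 (2Z,4E)-N-methoxy-N,3-dimethyl-5-(tributylstannyl)penta-2,4-dienamide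
Product: 12 (2Z,4E,6E,9S)-9-[(tert-butyldimethylsilyl)oxy]-N-methoxy-N,3,7-trimethylundeca-2,4,6,10-tetraenamide
Conditions: Pd2(dba)3 (cat.), AsPh3, CuI, NMP, rt
Reagents that add atoms: none
Why: Stille coupling with retention at both partners joins fragment 1 and fragment 2 at C1–C2.

**Step 8**
Reactants: 12 (2Z,4E,6E,9S)-9-[(tert-butyldimethylsilyl)oxy]-N-methoxy-N,3,7-trimethylundeca-2,4,6,10-tetraenamide
Product: 13 (2Z,4E)-5-[(2S,3S)-3-{(2S)-2-[(tert-butyldimethylsilyl)oxy]but-3-en-1-yl}-3-methyloxiran-2-yl]-N-methoxy-N,3-dimethylpenta-2,4-dienamide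
Conditions: L-fructose-derived Shi ketone (30 mol %), Oxone (2KHSO5·KHSO4·K2SO4), K2CO3, Bu4NHSO4, Na2B4O7 buffer, MeCN/CH2(OMe)2/H2O, 0 °C
Reagents that add atoms: potassium peroxymonosulfate, [K+].[O-]S(=O)(=O)OO
Why: Shi epoxidation through a spiro transition state attacks the most electron-rich, trisubstituted C10=C1 alkene of the triene, and the L-series ketone should give the (10S,1S)-oxirane, while the amide-conjugated and terminal alkenes are not attacked.

**Step 9**
Reactants: 13 (2Z,4E)-5-[(2S,3S)-3-{(2S)-2-[(tert-butyldimethylsilyl)oxy]but-3-en-1-yl}-3-methyloxiran-2-yl]-N-methoxy-N,3-dimethylpenta-2,4-dienamide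
Product: 14 (2Z)-3-[(5S)-5-{(2S)-2-[(tert-butyldimethylsilyl)oxy]but-3-en-1-yl}-5-methyl-2,5-dihydrofuran-2-yl]-N-methoxy-N-methylbut-2-enamide (both epimers at ring C2)
Conditions: Cu(hfacac)2 (copper bis(hexafluoroacetylacetonate), 5–10 mol %), toluene, 150 °C, sealed tube
Reagents that add atoms: none
Why: Lewis-acidic divalent copper binds the oxirane oxygen and the allylic C1–O bond ionises to a copper-bound tertiary C10 alkoxide and a C1–C2–C3 allyl cation; after rotation about C1–C2 the alkoxide collapses onto C3, so the ring O/C10/C1 grows by the two vinyl carbons into the ring O/C10/C1/C2/C3. The closest known reaction type is the copper-catalysed ring expansion of vinyl oxiranes to 2,5-dihydrofurans. The ring closes by alkoxide capture of the allyl-cation terminus, formally a 5-endo closure that is feasible because the electrophile is a cation (net 1,3-shift of oxygen). The C10–O bond is never broken, so C10 keeps the S configuration from step 8, while the new centre at C3 forms unselectively and is removed in step 11. The step needs C1–O rather than C10–O cleavage, closure at C3 rather than at C5, and retention of the 4Z-alkene; allylic stabilisation at C1 secures the first, and the carboxamide secures the other two by keeping positive charge off C5 so that C4=C5 stays a full double bond.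

**Step 10**
Reactants: 14 (2Z)-3-[(5S)-5-{(2S)-2-[(tert-butyldimethylsilyl)oxy]but-3-en-1-yl}-5-methyl-2,5-dihydrofuran-2-yl]-N-methoxy-N-methylbut-2-enamide
Product: 15 (2Z)-3-[(5S)-5-{(2S)-2-[(tert-butyldimethylsilyl)oxy]but-3-en-1-yl}-5-methyl-2,5-dihydrofuran-2-yl]but-2-enal
Conditions: iBu2AlH, THF, −78 °C; then aq. potassium sodium tartrate
Reagents that add atoms: none
Why: Hydride reduction of the N-methoxy-N-methylamide stops at the aldehyde oxidation level, and the Z-enal formed keeps C4=C5 electron-poor for step 11.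

**Step 11**
Reactants: 15 (2Z)-3-[(5S)-5-{(2S)-2-[(tert-butyldimethylsilyl)oxy]but-3-en-1-yl}-5-methyl-2,5-dihydrofuran-2-yl]but-2-enal
Product: 18 (2Z)-3-[(5S)-5-{(2S)-2-[(tert-butyldimethylsilyl)oxy]but-3-en-1-yl}-5-methyl-4-oxo-4,5-dihydrofuran-2-yl]but-2-enal, via allylic hydroperoxide 16 (not isolated), via peroxyacetate 17 (not isolated)
Conditions: O2, hν (visible), tetraphenylporphyrin (cat.), CH2Cl2, −20 °C; then Ac2O, pyridine, DMAP (cat.), 0 °C to rt
Reagents that add atoms: dioxygen, O=O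
Why: In the Schenck ene reaction singlet oxygen can abstract only the C3 hydrogen (C10 is quaternary), so oxygen enters at C1 and the double bond moves to C2=C3, and Kornblum–DeLaMare elimination of the acetylated hydroperoxide gives the C1 ketone, the enal and terminal vinyl alkenes being unreactive toward singlet oxygen.

**Step 12**
Reactants: 18 (2Z)-3-[(5S)-5-{(2S)-2-[(tert-butyldimethylsilyl)oxy]but-3-en-1-yl}-5-methyl-4-oxo-4,5-dihydrofuran-2-yl]but-2-enal
Product: 19 (2Z)-3-{(5S)-5-[(2S)-2-hydroxybut-3-en-1-yl]-5-methyl-4-oxo-4,5-dihydrofuran-2-yl}but-2-enal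
Conditions: HF·pyridine, pyridine, THF, 0 °C to rt
Reagents that add atoms: none
Why: Fluoride cleavage of the secondary silyl ether under buffered, non-basic conditions that the furanone and the Z-enal tolerate.

**Step 13**
Reactants: 19 (2Z)-3-{(5S)-5-[(2S)-2-hydroxybut-3-en-1-yl]-5-methyl-4-oxo-4,5-dihydrofuran-2-yl}but-2-enal; 20 2-(bromomethyl)acrylic acid
Product: 21 (2S)-1-{(2S)-2-methyl-3-oxo-5-[(2Z)-4-oxobut-2-en-2-yl]-2,3-dihydrofuran-2-yl}but-3-en-2-yl 2-(bromomethyl)prop-2-enoate
Conditions: DCC, DMAP (cat.), CH2Cl2, −20 to 0 °C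
Reagents that add atoms: none
Why: Steglich esterification of the secondary allylic alcohol at low temperature introduces the acrylate and allyl bromide units without displacement of the bromide.

**Step 14**
Reactants: 21 (2S)-1-{(2S)-2-methyl-3-oxo-5-[(2Z)-4-oxobut-2-en-2-yl]-2,3-dihydrofuran-2-yl}but-3-en-2-yl 2-(bromomethyl)prop-2-enoate
Product: 22 (2Z)-3-[(5S)-5-{[(2S)-4-(bromomethyl)-5-oxo-2,5-dihydrofuran-2-yl]methyl}-5-methyl-4-oxo-4,5-dihydrofuran-2-yl]but-2-enal
Conditions: second-generation Hoveyda–Grubbs catalyst, RuCl2(H2IMes)(=CH–C6H4-2-OiPr) (cat.), toluene, 80 °C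
Reagents that add atoms: none
Why: Ring-closing metathesis between the terminal vinyl group and the 1,1-disubstituted acrylate alkene closes the butenolide with loss of ethene, the electron-poor trisubstituted alkenes staying out of the catalytic cycle.

**Step 15**
Reactants: 22 (2Z)-3-[(5S)-5-{[(2S)-4-(bromomethyl)-5-oxo-2,5-dihydrofuran-2-yl]methyl}-5-methyl-4-oxo-4,5-dihydrofuran-2-yl]but-2-enal
Product: 24 (6R,7S,8S,10S)-6-hydroxy-1-oxo-3,10-epoxygermacra-2,4Z,11(13)-trien-12,8-olide, via allylchromium dichloride 23 (not isolated)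
Conditions: CrCl2 (excess), THF/DMF, high dilution, rt; then H2O
Reagents that add atoms: none
Why: In this intramolecular Nozaki–Hiyama (Barbier-type) allylation divalent chromium inserts into the allylic C–Br bond and the allylchromium adds through its γ-carbon C7 to the C6 aldehyde in a closed chair transition state, closing the ten-membered ring and creating the exo-methylene; C7 should form trans to the C9 substituent of the lactone, and because the lactone ring holds C8 trans to the CH2Cr group the anti adduct with 6R is expected.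

**Step 16**
Reactants: 25 methyl (Z)-2-methylbut-2-enoate (methyl angelate)
Product: 26 (Z)-2-methylbut-2-en-1-ol
Conditions: iBu2AlH, CH2Cl2, −78 to 0 °C; then aq. potassium sodium tartrate
Reagents that add atoms: none
Why: Hydride reduction of the ester to the allylic alcohol at low temperature keeps the Z-geometry.

**Step 17**
Reactants: 26 (Z)-2-methylbut-2-en-1-ol
Product: 27 [(2R,3S)-2,3-dimethyloxiran-2-yl]methanol
Conditions: Ti(OiPr)4, D-(−)-diethyl tartrate, tBuOOH, 4 Å molecular sieves, CH2Cl2, −20 °C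
Reagents that add atoms: tert-butyl hydroperoxide, CC(C)(C)OO
Why: Sharpless asymmetric epoxidation with D-(−)-tartrate should deliver oxygen to the face that gives the (2R,3S)-epoxy alcohol, and the Z-geometry fixes the cis relation of CH2OH and the C3 methyl.

**Step 18**
Reactants: 27 [(2R,3S)-2,3-dimethyloxiran-2-yl]methanol
Product: 28 (2S,3S)-2,3-dimethyloxirane-2-carboxylic acid
Conditions: RuCl3·xH2O (cat.), NaIO4, CCl4/MeCN/H2O, rt
Reagents that add atoms: sodium periodate, [Na+].[O-]I(=O)(=O)=O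
Why: Catalytic ruthenium tetroxide oxidation takes the primary alcohol to the acid without opening the oxirane, and the C2 descriptor changes to S by CIP ranking only.

**Step 19**
Reactants: 24 (6R,7S,8S,10S)-6-hydroxy-1-oxo-3,10-epoxygermacra-2,4Z,11(13)-trien-12,8-olide; 28 (2S,3S)-2,3-dimethyloxirane-2-carboxylic acid
Product: 29 (6S,7R,8S,10S)-6-{[(2S,3S)-2,3-dimethyloxirane-2-carbonyl]oxy}-1-oxo-3,10-epoxygermacra-2,4Z,11(13)-trien-12,8-olide (CNP0258430.1)
Conditions: PPh3, DIAD, toluene, 0 °C to rt (phosphine and azodicarboxylate premixed)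
Reagents that add atoms: none
Why: Mitsunobu esterification activates the C6 hydroxyl and the carboxylate displaces it in an SN2 reaction with inversion, turning 6R into the 6S ester of the target.

**Compound list**

1 | (R)-2-vinyloxirane | C=C[C@@H]1CO1 | starting material
2 | (S)-hex-1-en-5-yn-3-ol | C=C[C@@H](O)CC#C | intermediate
3 | (S)-tert-butyl(hex-1-en-5-yn-3-yloxy)dimethylsilane | C=C[C@@H](O[Si](C)(C)C(C)(C)C)CC#C | intermediate
4 | dimethyl[(1E,4S)-4-(tert-butyldimethylsilyloxy)-2-methylhexa-1,5-dien-1-yl]alane | C=C[C@@H](O[Si](C)(C)C(C)(C)C)C/C(C)=C/[Al](C)C | intermediate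
5 | tert-butyl{[(3S,5E)-6-iodo-5-methylhexa-1,5-dien-3-yl]oxy}dimethylsilane | C=C[C@@H](O[Si](C)(C)C(C)(C)C)C/C(C)=C/I | intermediate
6 | but-2-ynoic acid | CC#CC(=O)O | starting material
7 | (Z)-3-iodobut-2-enoic acid | I/C(C)=C\C(=O)O | intermediate
8 | (Z)-3-iodobut-2-enoyl chloride | I/C(C)=C\C(=O)Cl | intermediate
9 | (Z)-3-iodo-N-methoxy-N-methylbut-2-enamide | I/C(C)=C\C(=O)N(C)OC | intermediate
10 | (E)-1,2-bis(tributylstannyl)ethene | CCCC[Sn](CCCC)(CCCC)/C=C/[Sn](CCCC)(CCCC)CCCC | starting material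
11 | (2Z,4E)-N-methoxy-N,3-dimethyl-5-(tributylstannyl)penta-2,4-dienamide | CCCC[Sn](CCCC)(CCCC)/C=C/C(C)=C\C(=O)N(C)OC | intermediate
12 | (2Z,4E,6E,9S)-9-[(tert-butyldimethylsilyl)oxy]-N-methoxy-N,3,7-trimethylundeca-2,4,6,10-tetraenamide | C=C[C@@H](O[Si](C)(C)C(C)(C)C)C/C(C)=C/C=C/C(C)=C\C(=O)N(C)OC | intermediate
13 | (2Z,4E)-5-[(2S,3S)-3-{(2S)-2-[(tert-butyldimethylsilyl)oxy]but-3-en-1-yl}-3-methyloxiran-2-yl]-N-methoxy-N,3-dimethylpenta-2,4-dienamide | C=C[C@@H](O[Si](C)(C)C(C)(C)C)C[C@]1(C)O[C@H]1/C=C/C(C)=C\C(=O)N(C)OC | intermediate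
14 | (2Z)-3-[(5S)-5-{(2S)-2-[(tert-butyldimethylsilyl)oxy]but-3-en-1-yl}-5-methyl-2,5-dihydrofuran-2-yl]-N-methoxy-N-methylbut-2-enamide (epimers at ring C2) | C=C[C@@H](O[Si](C)(C)C(C)(C)C)C[C@]1(C)OC(/C(C)=C\C(=O)N(C)OC)C=C1 | intermediate
15 | (2Z)-3-[(5S)-5-{(2S)-2-[(tert-butyldimethylsilyl)oxy]but-3-en-1-yl}-5-methyl-2,5-dihydrofuran-2-yl]but-2-enal (epimers at ring C2) | C=C[C@@H](O[Si](C)(C)C(C)(C)C)C[C@]1(C)OC(/C(C)=C\C=O)C=C1 | intermediate
16 | (2Z)-3-[(5S)-5-{(2S)-2-[(tert-butyldimethylsilyl)oxy]but-3-en-1-yl}-4-hydroperoxy-5-methyl-4,5-dihydrofuran-2-yl]but-2-enal (epimers at ring C4) | C=C[C@@H](O[Si](C)(C)C(C)(C)C)C[C@]1(C)OC(/C(C)=C\C=O)=CC1OO | intermediate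
17 | (2Z)-3-[(5S)-4-(acetylperoxy)-5-{(2S)-2-[(tert-butyldimethylsilyl)oxy]but-3-en-1-yl}-5-methyl-4,5-dihydrofuran-2-yl]but-2-enal (epimers at ring C4) | C=C[C@@H](O[Si](C)(C)C(C)(C)C)C[C@]1(C)OC(/C(C)=C\C=O)=CC1OOC(C)=O | intermediate
18 | (2Z)-3-[(5S)-5-{(2S)-2-[(tert-butyldimethylsilyl)oxy]but-3-en-1-yl}-5-methyl-4-oxo-4,5-dihydrofuran-2-yl]but-2-enal | C=C[C@@H](O[Si](C)(C)C(C)(C)C)C[C@]1(C)OC(/C(C)=C\C=O)=CC1=O | intermediate
19 | (2Z)-3-{(5S)-5-[(2S)-2-hydroxybut-3-en-1-yl]-5-methyl-4-oxo-4,5-dihydrofuran-2-yl}but-2-enal | C=C[C@@H](O)C[C@]1(C)OC(/C(C)=C\C=O)=CC1=O | intermediate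
20 | 2-(bromomethyl)acrylic acid | C=C(CBr)C(=O)O | starting material
21 | (2S)-1-{(2S)-2-methyl-3-oxo-5-[(2Z)-4-oxobut-2-en-2-yl]-2,3-dihydrofuran-2-yl}but-3-en-2-yl 2-(bromomethyl)prop-2-enoate | C=C[C@@H](OC(=O)C(=C)CBr)C[C@]1(C)OC(/C(C)=C\C=O)=CC1=O | intermediate
22 | (2Z)-3-[(5S)-5-{[(2S)-4-(bromomethyl)-5-oxo-2,5-dihydrofuran-2-yl]methyl}-5-methyl-4-oxo-4,5-dihydrofuran-2-yl]but-2-enal | BrCC1=C[C@H](C[C@]2(C)OC(/C(C)=C\C=O)=CC2=O)OC1=O | intermediate
23 | allylchromium dichloride derived from 22 (CrCl2 in place of Br) | Cl[Cr](Cl)CC1=C[C@H](C[C@]2(C)OC(/C(C)=C\C=O)=CC2=O)OC1=O | intermediate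
24 | (6R,7S,8S,10S)-6-hydroxy-1-oxo-3,10-epoxygermacra-2,4Z,11(13)-trien-12,8-olide | C=C1C(=O)O[C@H]2C[C@]3(C)OC(=CC3=O)/C(C)=C\[C@@H](O)[C@H]12 | intermediate
25 | methyl (Z)-2-methylbut-2-enoate (methyl angelate) | C/C=C(/C)C(=O)OC | starting material
26 | (Z)-2-methylbut-2-en-1-ol | C/C=C(/C)CO | intermediate
27 | [(2R,3S)-2,3-dimethyloxiran-2-yl]methanol | OC[C@@]1(C)O[C@H]1C | intermediate
28 | (2S,3S)-2,3-dimethyloxirane-2-carboxylic acid | OC(=O)[C@@]1(C)O[C@H]1C | intermediate
29 | (6S,7R,8S,10S)-6-{[(2S,3S)-2,3-dimethyloxirane-2-carbonyl]oxy}-1-oxo-3,10-epoxygermacra-2,4Z,11(13)-trien-12,8-olide (CNP0258430.1) | C=C1C(=O)O[C@H]2C[C@]3(C)OC(=CC3=O)/C(C)=C\[C@H](OC(=O)[C@@]3(C)O[C@H]3C)[C@H]12 | target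

**Step count.** Total: 19 steps. Longest linear sequence: 13 steps (steps 1, 2, 3, 7, 8, 9, 10, 11, 12, 13, 14, 15, 19).

**Steps most likely to fail**

Step 9 (ring expansion). The oxirane may ionise at the tertiary C10–O bond and undergo a 1,2-shift to a ketone, or the dienamide may lose its Z-geometry at 150 °C, instead of the allylic C1–O ionisation and oxygen transfer to C3. The fallback sets out from 13. Zerovalent palladium and acetic acid (Pd(PPh3)4, AcOH, THF) open the vinyl oxirane in the 1,4-sense to (2Z,5E,7S,9S)-4-acetoxy-9-[(tert-butyldimethylsilyl)oxy]-7-hydroxy-N-methoxy-N,3,7-trimethylundeca-2,5,10-trienamide F1. A second treatment with Pd(PPh3)4 and Et3N in warm THF ionises the allylic acetate, and the C10 hydroxyl closes the five-membered ring by intramolecular allylic etherification. The fallback rejoins the route at 14.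

Step 11 (ene oxidation). The ene reaction at the cis-disubstituted ring alkene may be slow, so that photo-oxidation of the aldehyde or sensitised Z/E isomerisation competes. The fallback sets out from 15. Epoxidation of the ring alkene (mCPBA, NaHCO3, CH2Cl2) gives (2Z)-3-[(4S)-4-{(2S)-2-[(tert-butyldimethylsilyl)oxy]but-3-en-1-yl}-4-methyl-3,6-dioxabicyclo[3.1.0]hexan-2-yl]but-2-enal F2. DBU removes the C3 proton, which is vinylogous to the aldehyde, and opens the oxirane to (2Z)-3-[(5S)-5-{(2S)-2-[(tert-butyldimethylsilyl)oxy]but-3-en-1-yl}-4-hydroxy-5-methyl-4,5-dihydrofuran-2-yl]but-2-enal F3. Dess–Martin oxidation of the allylic alcohol rejoins the route at 18.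

Step 15 (macrocyclisation). Oligomerisation may outrun ring closure, facial selectivity at the aldehyde may be poor or reversed, or the C6 alkoxide may migrate onto the lactone carbonyl.

**Further compounds**

F1 | step 9 | (2Z,5E,7S,9S)-4-acetoxy-9-[(tert-butyldimethylsilyl)oxy]-7-hydroxy-N-methoxy-N,3,7-trimethylundeca-2,5,10-trienamide | C=C[C@@H](O[Si](C)(C)C(C)(C)C)C[C@](C)(O)/C=C/C(OC(C)=O)/C(C)=C\C(=O)N(C)OC
F2 | step 11 | (2Z)-3-[(4S)-4-{(2S)-2-[(tert-butyldimethylsilyl)oxy]but-3-en-1-yl}-4-methyl-3,6-dioxabicyclo[3.1.0]hexan-2-yl]but-2-enal | C=C[C@@H](O[Si](C)(C)C(C)(C)C)C[C@]1(C)OC(/C(C)=C\C=O)C2OC12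
F3 | step 11 | (2Z)-3-[(5S)-5-{(2S)-2-[(tert-butyldimethylsilyl)oxy]but-3-en-1-yl}-4-hydroxy-5-methyl-4,5-dihydrofuran-2-yl]but-2-enal | C=C[C@@H](O[Si](C)(C)C(C)(C)C)C[C@]1(C)OC(/C(C)=C\C=O)=CC1O
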